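## Retrosynthetic overview
1. The acid comes from Pinnick oxidation of the bicyclic aldehyde. An ester on this doubly neopentyl carbon would be very hard to hydrolyse.
2. Both carbocycles form together in the penultimate step. An intramolecular Diels–Alder (IMDA) reaction of an acyclic (2E,4Z,6S,7E,9E,11E,13E)-hexaenal makes C2–C10 and C3–C7. This closes the cyclohexene and the cyclopentene and sets four stereocentres from C6.
3. The hexaenal comes from a C3–C4 alkenyl–alkenyl Negishi coupling of a (Z)-vinyl iodide with the alkenylalane made from propargyl alcohol and Me3Al.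
4. The phenyl-tetraene arm comes from three iterative formyl-ylide Wittig homologations (C7=C8, C9=C10, C11=C12) and a benzylphosphonate HWE reaction (C13=C14).
5. The C6 stereocentre comes from (S)-Roche ester, and the 4Z geometry from a Stork–Zhao iodo-olefination.

Assumption: the chain is numbered C1 (carboxyl) to C14 (PhCH=). The IMDA is assumed to follow the CHO-endo, A1,3-controlled pathway, which is the one that matches the given stereochemistry.

## Route

**Step 1**
Reactants: 1, methyl (S)-3-hydroxy-2-methylpropanoate ((S)-Roche ester)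
Product: 2, methyl (S)-3-[(tert-butyldimethylsilyl)oxy]-2-methylpropanoate
Conditions: TBSCl, imidazole, CH2Cl2, 0 °C → rt
Reagents that add atoms: TBSCl, CC(C)(C)[Si](C)(C)Cl
Why: Standard silyl ether protection differentiates the two termini, and the stereocentre (future C6) is untouched.

**Step 2**
Reactants: 2
Product: 3, (S)-3-[(tert-butyldimethylsilyl)oxy]-2-methylpropanal
Conditions: DIBAL-H (1.05 equiv), CH2Cl2, −78 °C; MeOH, aq. Rochelle salt
Reagents that add atoms: none
Why: In this partial DIBAL reduction the aluminium hemiacetal survives at −78 °C and collapses only on quench, and the cold non-basic work-up preserves the α-centre.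

**Step 3**
Reactants: 3; 4, ethyltriphenylphosphonium iodide
Product: 5, (R,Z)-tert-butyl[(4-iodo-2-methylpent-3-en-1-yl)oxy]dimethylsilane (I cis to the chain)
Conditions: 4, n-BuLi, THF, rt; I2, −78 °C; NaHMDS, −20 °C; then 3, −78 → −20 °C
Reagents that add atoms: 4, CC[P+](c1ccccc1)(c1ccccc1)c1ccccc1.[I-]; iodine, II
Why: Stork–Zhao olefination with the non-stabilised ylide Ph3P=C(I)Me is kinetically Z-selective, which fixes the future 4Z geometry, and it runs cold enough to avoid epimerisation.

**Step 4**
Reactants: 5
Product: 6, (2R,3Z)-4-iodo-2-methylpent-3-en-1-ol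
Conditions: CSA (10 mol %), MeOH/CH2Cl2, 0 °C
Reagents that add atoms: none
Why: Acid-catalysed methanolysis removes the primary TBS ether, and the vinyl iodide is inert to these conditions.

**Step 5**
Reactants: 6
Product: 7, (2R,3Z)-4-iodo-2-methylpent-3-enal (used crude)
Conditions: DMP, NaHCO3, CH2Cl2, 0 °C → rt
Reagents that add atoms: none
Why: Dess–Martin oxidation is neutral, and A1,3 strain from the Z-alkene holds the α-C–H in the alkene plane, which disfavours enolisation and conjugation.

**Step 6**
Reactants: 7; 8, 2-(triphenylphosphoranylidene)propanal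
Product: 9, (2E,4S,5Z)-6-iodo-2,4-dimethylhepta-2,5-dienal
Conditions: 8 (1.3 equiv), PhMe, 80 °C
Reagents that add atoms: 8, CC(C=O)=P(c1ccccc1)(c1ccccc1)c1ccccc1
Why: The Wittig reaction of a stabilised ylide is E-selective (C7=C8), uses no external base, and gives the enal without redox adjustment.

**Step 7**
Reactants: 9; 8
Product: 10, (2E,4E,6S,7Z)-8-iodo-2,4,6-trimethylnona-2,4,7-trienal
Conditions: 8 (1.5 equiv), PhMe, 110 °C
Reagents that add atoms: 8 (SMILES as above)
Why: A second E-selective stabilised Wittig homologation forms C9=C10, and the more conjugated product reacts more slowly than 9.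

**Step 8**
Reactants: 10; 8
Product: 11, (2E,4E,6E,8S,9Z)-10-iodo-2,4,6,8-tetramethylundeca-2,4,6,9-tetraenal
Conditions: 8 (1.5 equiv), PhMe, 110 °C, dark
Reagents that add atoms: 8 (SMILES as above)
Why: A third E-selective stabilised Wittig homologation forms C11=C12.

**Step 9**
Reactants: 11; 12, diethyl benzylphosphonate
Product: 13, [(1E,3E,5E,7E,9S,10Z)-11-iodo-3,5,7,9-tetramethyldodeca-1,3,5,7,10-pentaen-1-yl]benzene
Conditions: 12, n-BuLi, THF, −78 °C; then 11, −78 °C → rt, dark
Reagents that add atoms: 12, CCOP(=O)(Cc1ccccc1)OCC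
Why: The Horner–Wadsworth–Emmons reaction gives the E-styryl bond, and the pre-formed anion adds to the CHO faster than it removes the remote C6–H.

**Step 10**
Reactants: 13; 14, propargyl alcohol
Product: 15, (2E,4Z,6S,7E,9E,11E,13E)-2,4,6,8,10,12-hexamethyl-14-phenyltetradeca-2,4,7,9,11,13-hexaen-1-ol
Conditions: 14, Me3Al, Cp2ZrCl2 (cat.), (CH2Cl)2, 0 °C → rt; evaporate; then 13, ZnCl2, Pd(PPh3)4 (5 mol %), THF, rt, dark
Reagents that add atoms: 14, C#CCO; trimethylaluminium, C[Al](C)C
Why: Negishi carboalumination adds Me and Al syn with Al at the terminus (sets 2E), and the Pd/Zn Negishi coupling retains geometry at both sp2 carbons (keeps 4Z) while the OH is masked in situ as its aluminium alkoxide.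

**Step 11**
Reactants: 15
Product: 16, (2E,4Z,6S,7E,9E,11E,13E)-2,4,6,8,10,12-hexamethyl-14-phenyltetradeca-2,4,7,9,11,13-hexaenal
Conditions: MnO2, CH2Cl2, 0 °C → rt, dark; filter, use directly
Reagents that add atoms: none
Why: This neutral allylic oxidation activates the dienophile without E/Z scrambling.

**Step 12**
Reactants: 16
Product: 17, (1R,3aR,4R,5S,7aS)-1,3,4,5,7-pentamethyl-5-[(1E,3E)-2-methyl-4-phenylbuta-1,3-dienyl]-3a,4,5,7a-tetrahydro-1H-indene-4-carbaldehyde
Conditions: PhMe (5 mM), BHT, 25 → 60 °C, dark
Reagents that add atoms: none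
Why: In this type-1 IMDA (C7–C10 diene, C2=C3 enal) the CHO-endo/tether-exo transition state gives the trans ring fusion, the E,E-diene and E-dienophile geometries place CHO cis to the dienyl chain on the two quaternary carbons, and A1,3 strain (C6–H eclipsing C7=C8 next to C8-Me) exposes one diene face, so 6S sets all four new centres.

**Step 13**
Reactants: 17
Product: 18, 27-nor-zyggomphic acid B
Conditions: NaClO2, NaH2PO4, 2-methyl-2-butene (excess), t-BuOH/THF/H2O, 0 °C → rt
Reagents that add atoms: sodium chlorite, [Na+].[O-]Cl=O
Why: Pinnick oxidation converts the aldehyde to the acid, the aldehyde has no α-H so nothing can epimerise, and the scavenger protects the alkenes from HOCl.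

## Compound list
1 | methyl (S)-3-hydroxy-2-methylpropanoate | COC(=O)[C@@H](C)CO | starting material
2 | TBS ether of 1 | COC(=O)[C@@H](C)CO[Si](C)(C)C(C)(C)C | intermediate
3 | (S)-3-(TBSO)-2-methylpropanal | O=C[C@@H](C)CO[Si](C)(C)C(C)(C)C | intermediate
4 | ethyltriphenylphosphonium iodide | CC[P+](c1ccccc1)(c1ccccc1)c1ccccc1.[I-] | starting material
5 | (R,Z)-vinyl iodide TBS ether | C/C(I)=C/[C@@H](C)CO[Si](C)(C)C(C)(C)C | intermediate
6 | (2R,3Z)-4-iodo-2-methylpent-3-en-1-ol | C/C(I)=C/[C@@H](C)CO | intermediate
7 | (2R,3Z)-4-iodo-2-methylpent-3-enal | C/C(I)=C/[C@@H](C)C=O | intermediate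
8 | 2-(triphenylphosphoranylidene)propanal | CC(C=O)=P(c1ccccc1)(c1ccccc1)c1ccccc1 | starting material
9 | iodo-dienal | C/C(I)=C/[C@@H](C)/C=C(C)/C=O | intermediate
10 | iodo-trienal | C/C(I)=C/[C@@H](C)/C=C(C)/C=C(C)/C=O | intermediate
11 | iodo-tetraenal | C/C(I)=C/[C@@H](C)/C=C(C)/C=C(C)/C=C(C)/C=O | intermediate
12 | diethyl benzylphosphonate | CCOP(=O)(Cc1ccccc1)OCC | starting material
13 | phenyl iodo-pentaene | C/C(I)=C/[C@@H](C)/C=C(C)/C=C(C)/C=C(C)/C=C/c1ccccc1 | intermediate
14 | propargyl alcohol | C#CCO | starting material
15 | hexaenol | OC/C(C)=C/C(C)=C\[C@@H](C)/C=C(C)/C=C(C)/C=C(C)/C=C/c1ccccc1 | intermediate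
16 | hexaenal | O=C/C(C)=C/C(C)=C\[C@@H](C)/C=C(C)/C=C(C)/C=C(C)/C=C/c1ccccc1 | intermediate
17 | bicyclic aldehyde | CC1=C[C@](C)(/C=C(C)/C=C/c2ccccc2)[C@](C)(C=O)[C@H]2C(C)=C[C@@H](C)[C@H]12 | intermediate
18 | 27-nor-zyggomphic acid B | CC1=C[C@](C)(/C=C(C)/C=C/c2ccccc2)[C@](C)(C(=O)O)[C@H]2C(C)=C[C@@H](C)[C@H]12 | target

## Step count and risks
Total steps: 13. Steps 11 and 12 can be telescoped into one operation.
Longest linear sequence: 13, from (S)-Roche ester. All other building blocks are purchased.

Steps most likely to fail:

1. **Step 12 (IMDA).**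
   - Risks: two contiguous quaternary centres must form, the cis-fused adduct may compete, and 16 may undergo a 1,5-H shift or polyene decomposition.
   - Fallback: cyclise first and extend the side chain afterwards. Reduce dienal 10 and protect it as the C11 CH2OTBS ether, then apply the chemistry of steps 10 and 11.
   - This shorter enal (an isolated diene in place of the styryl-tetraene) should tolerate Me2AlCl at −78 °C, which enforces the CHO-endo mode.
   - After cyclisation, oxidise C1 to the acid, unmask C11 and oxidise it to the aldehyde, then build the side chain on the bicycle with 8 followed by 12.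

2. **Step 10 (late coupling of a hindered Z-iodide on a polyene).**
   - Risks: methyl transfer from residual Me3Al, Z/E erosion, or Heck-type side reactions.
   - Fallback: make C2=C3 by olefination rather than C3–C4 by coupling. Treat 13 with t-BuLi at −100 °C and then DMF to give the (Z)-enal, then run a Wittig reaction with 8 to give 16 directly.

3. **Steps 5 and 6 (α-methyl-β,γ-unsaturated aldehyde 7 in a hot Wittig reaction).**
   - Risks: epimerisation at C6 or migration of the alkene into conjugation.
   - Fallback: reverse the order of olefinations, starting from (R)-Roche ester. Build the E-polyene arm first on the robust TBSO-aldehyde.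
   - Then deprotect and oxidise, so that the labile aldehyde only meets the −78 °C Stork–Zhao ylide.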